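**The invariant.** The flask is closed, so L, D, Q, J and Z together always equal the L charged, and the first step moves material within the pool of L and D without changing its size.

L 0.55 M; time 2.0 h

    L ⇌ D (K1 = 0.66, k1 = 9.80 × 10⁻⁴ s⁻¹)
    D ⇌ Q (K2 = 1.75, k2 = 6.97 × 10⁻⁵ s⁻¹)
    Q ⇌ J (K3 = 0.51, k3 = 9.32 × 10⁻⁵ s⁻¹)
    Z ⇌ D, rate k4*(cs4 - [D]) while solid is left; crystals form when [D] > cs4 (cs4 = 0.40 M, k4 = 0.00187 s⁻¹)

- what is said of D includes Z
- Z is a solid; its amount is given per volume of the solution
- run time (flask): 2.0 h

1. D and Z together at 2.0 h, in percent of the L charged
2. concentration of D in solution at 2.0 h, in percent of saturation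

**First estimate.** We carry one quantity: 39.8 % is the D share of the pool, the first equilibrium constant over one plus itself. Even with the whole charge in the pool, D comes to 0.219 M, less than the solubility of 0.40 M, so we expect no crystals in this flask.

**First doubt.** Has the first step had time to balance? Its relaxation half-life, both ways together, is 0.0781 h, short against the 2.0 h, so we apply the share at the asked time.

**Second doubt.** The pool is not sealed: D leaks to Q. We compute this as a correction: the pool drains at the second rate constant times the share, 0.0998 h⁻¹. On this estimate it keeps 81.9 % of the charge, which puts D at 32.6 %.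

**Third doubt.** Q returns, though, at 0.143 h⁻¹ per unit of Q, faster than the leak per unit of pool, so we cannot ignore it. Pool and Q relax as a pair at 0.243 h⁻¹, towards a pool of 59.0 %. On this estimate the pool holds 84.2 % after the run time. We leave J out and commit to 33.5 % for D and Z together and 46.0 % of saturation.

**The forecast.** The forecast gave 33.3 % (32 % to 34.5 %) and 45.8 % (44 % to 47.5 %), holding that “no crystals ever form and Z stays at zero”. Its figures lie close to ours but are not the same.

**The share applied.** The simulation gives 33.3 % and 45.7 %, with Z at 0 %, so the forecast held. The reading of D over L and D at that time is 39.2 %, near the share of 39.8 %. The main reason D and Z stay this low is the falling back of D to L: with that return struck out they reach 69.9 %, not 33.3 %. In the neighbouring flask with 2.2 M of L, the share gives 0.876 M, above the solubility, and there Z holds 44.1 % of the L charged.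

The constants used here were set for the occasion; the flask was simulated.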